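Cuts: the lactone acyl bond O2–C1 is opened first, C3–O2 is traced back to a C3–B bond, and then C3–C4 is cut. The C8 phenol and the chain-end alcohol are carried as a methyl ether and a TBS ether.
Enabling feature: C3 is the only stereocentre, a secondary carbinol carbon of lactone ring B lying between the benzylic methylene C4 and an unbranched eleven-carbon chain. C3 plus chain is therefore C1–C12 of a plain primary alcohol, and C3 can act as a chiral α-oxy carbanion.
Forward, two halves: dodecane-1,12-diol is desymmetrised as its mono-TBS ether and converted to the diisopropylcarbamate. Ring A is bought with C1 and C4 in place, and its methyl group (C4) is borylated.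
Union and ring: lithiation–borylation joins C3 to C4 without closing a ring. Ring B closes afterwards by B-to-O oxidation and lactonisation, and one BCl3/MeOH operation frees both hydroxyl groups.
Stereochemistry: (−)-sparteine-directed deprotonation sets C3, and borylation (retention), 1,2-shift (inversion) and oxidation (retention) relay it to (3R).

Key step: step 4

Assumption: locants are those of 3,4-dihydroisocoumarin (C1 carbonyl, O2, C3, C4, C4a, C5–C8, C8a), and s-BuLi/(−)-sparteine is taken to remove the pro-S proton next to the carbamate oxygen, as it does for primary O-alkyl carbamates in general.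

Step 1
Reactants: 1 dodecane-1,12-diol
Product: 3 12-(tert-butyldimethylsilyloxy)dodecan-1-ol, via monosodium alkoxide 2 (not isolated)
Conditions: NaH (1.0 equiv), THF, rt; TBSCl (1.0 equiv), rt
Reagents that add atoms: tert-butyldimethylsilyl chloride (TBSCl), CC(C)(C)[Si](C)(C)Cl
Why: One equivalent of NaH converts the diol into its sparingly soluble monosodium alkoxide, which is silylated faster than a neutral hydroxyl group, so this O-silylation of a symmetrical diol should stop mainly at the mono-TBS ether, with leftover diol and bis-ether removed by chromatography.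

Step 2
Reactants: 3 12-(tert-butyldimethylsilyloxy)dodecan-1-ol; 4 N,N-diisopropylcarbamoyl chloride
Product: 5 12-(tert-butyldimethylsilyloxy)dodecyl N,N-diisopropylcarbamate
Conditions: 4 (1.2 equiv), Et3N (1.5 equiv), CH2Cl2, reflux
Reagents that add atoms: N,N-diisopropylcarbamoyl chloride 4, CC(C)N(C(C)C)C(=O)Cl
Why: O-Acylation of the remaining primary alcohol by the carbamoyl chloride under amine base is the standard entry to N,N-diisopropylcarbamates, and the TBS ether is inert to these conditions.

Step 3
Reactants: 6 methyl 2,4-dimethoxy-6-methylbenzoate; 7 2-isopropoxy-4,4,5,5-tetramethyl-1,3,2-dioxaborolane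
Product: 10 methyl 2,4-dimethoxy-6-[(4,4,5,5-tetramethyl-1,3,2-dioxaborolan-2-yl)methyl]benzoate, via benzylic lithium species 8 (not isolated), via isopropoxy borate complex 9 (not isolated)
Conditions: LDA (1.1 equiv), THF, −78 °C, slow addition of 6; 7 (1.3 equiv), −78 °C; 1 M aq HCl, −78 °C → rt
Reagents that add atoms: 2-isopropoxy-4,4,5,5-tetramethyl-1,3,2-dioxaborolane 7, CC(C)OB1OC(C)(C)C(C)(C)O1
Why: In this lateral lithiation the ortho ester acidifies the C6 methyl group, so lithium diisopropylamide at −78 °C gives the benzylic lithium species without touching the doubly ortho-substituted ester, and carbon rather than oxygen is captured by the borolane (electrophilic borylation of an organolithium) because only that restores aromaticity, giving a borate that persists until the cold quench expels isopropanol.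

Step 4
Reactants: 5 12-(tert-butyldimethylsilyloxy)dodecyl N,N-diisopropylcarbamate; 10 methyl 2,4-dimethoxy-6-[(4,4,5,5-tetramethyl-1,3,2-dioxaborolan-2-yl)methyl]benzoate
Product: 13 methyl 2-[(2R)-13-(tert-butyldimethylsilyloxy)-2-(4,4,5,5-tetramethyl-1,3,2-dioxaborolan-2-yl)tridecyl]-4,6-dimethoxybenzoate, via lithiated carbamate sparteine complex 11 (not isolated), via boronate ate complex 12 (not isolated)
Conditions: 5 (1.3 equiv), (−)-sparteine (1.3 equiv), s-BuLi (1.2 equiv), Et2O, −78 °C, 5 h; 10 (1.0 equiv), Et2O, −78 °C, 1 h; MgBr2·OEt2 (1.5 equiv), −78 °C → reflux, 16 h; aq NH4Cl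
Reagents that add atoms: none
Why: s-BuLi bound to (−)-sparteine removes the pro-S proton next to the carbamate oxygen of 5 (carbamate-directed asymmetric deprotonation) to give the configurationally stable (S)-organolithium 11, which attacks the vacant orbital on boron of 10 with retention and forms ate complex 12. On warming with MgBr2·OEt2 the benzylic carbon C4 shifts from boron to C3 antiperiplanar to the departing carbamate, so that the C3–C4 bond forms with inversion at C3 and boron remains on C3, which is the established lithiation–borylation (stereospecific 1,2-metallate rearrangement) of sparteine-complexed primary alkyl carbamates with pinacol boronic esters, benzylic ones included. No ring is closed. The one new stereocentre C3 is controlled by the chiral diamine alone, and the retention–inversion sequence turns (S)-11 into (R)-13, whose boron occupies exactly the place of O2 in the target. The step needs chemoselectivity for boron over the methyl ester and over the acidic benzylic C–H bonds of 10, which is secured by the very fast complexation of an unhindered primary pinacol boronate at −78 °C, by the two ortho substituents that flank the ester, and by keeping 5 in slight excess over s-BuLi so that no free alkyllithium meets 10. Double homologation is not expected because surplus 11 decomposes well below the temperature at which 12 rearranges.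

Step 5
Reactants: 13 methyl 2-[(2R)-13-(tert-butyldimethylsilyloxy)-2-(4,4,5,5-tetramethyl-1,3,2-dioxaborolan-2-yl)tridecyl]-4,6-dimethoxybenzoate
Product: 15 (3R)-3-[11-(tert-butyldimethylsilyloxy)undecyl]-6,8-dimethoxy-3,4-dihydro-1H-isochromen-1-one, via hydroxy ester 14 (not isolated)
Conditions: 30% aq H2O2, 2 M aq NaOH, THF, 0 °C → rt; aq citric acid to pH 4
Reagents that add atoms: hydrogen peroxide, OO
Why: Hydroperoxide adds to boron and C3 shifts from boron to oxygen with retention of configuration (standard boronic ester oxidation), after which the C3 alkoxide closes ring B on the adjacent methyl ester by 6-exo-trig acyl substitution just as the alkoxides formed from lithiated toluates and aldehydes do, while the mild acidification re-closes any hydroxy acid formed by hydroxide and leaves the TBS ether intact.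

Step 6
Reactants: 15 (3R)-3-[11-(tert-butyldimethylsilyloxy)undecyl]-6,8-dimethoxy-3,4-dihydro-1H-isochromen-1-one
Product: 17 (3R)-8-hydroxy-3-(11-hydroxyundecyl)-6-methoxy-3,4-dihydro-1H-isochromen-1-one, via 8-hydroxy silyl ether 16 (not isolated)
Conditions: BCl3 (1 M in CH2Cl2, 3 equiv), CH2Cl2, −78 → 0 °C; then MeOH, 0 °C → rt
Reagents that add atoms: none
Why: BCl3 is held in a six-membered chelate between the C1 carbonyl oxygen and the C8 methoxy oxygen, so chloride removes only that methyl group and the unchelated C6 methoxy group stays (the usual peri-selective demethylation of 6,8-dimethoxy-3,4-dihydroisocoumarins), and quenching with methanol produces methanolic HCl, which solvolyses the boron phenolate and the primary TBS ether without affecting C3.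

Compound list
1 | dodecane-1,12-diol | OCCCCCCCCCCCCO | starting material
2 | sodium 12-hydroxydodecan-1-olate | [Na+].[O-]CCCCCCCCCCCCO | intermediate
3 | 12-(tert-butyldimethylsilyloxy)dodecan-1-ol | OCCCCCCCCCCCCO[Si](C)(C)C(C)(C)C | intermediate
4 | N,N-diisopropylcarbamoyl chloride | CC(C)N(C(C)C)C(=O)Cl | starting material
5 | 12-(tert-butyldimethylsilyloxy)dodecyl N,N-diisopropylcarbamate | CC(C)N(C(C)C)C(=O)OCCCCCCCCCCCCO[Si](C)(C)C(C)(C)C | intermediate
6 | methyl 2,4-dimethoxy-6-methylbenzoate | COC(=O)c1c(C)cc(OC)cc1OC | starting material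
7 | 2-isopropoxy-4,4,5,5-tetramethyl-1,3,2-dioxaborolane | CC(C)OB1OC(C)(C)C(C)(C)O1 | starting material
8 | methyl 2-(lithiomethyl)-4,6-dimethoxybenzoate | COC(=O)c1c(C[Li])cc(OC)cc1OC | intermediate
9 | lithium [3,5-dimethoxy-2-(methoxycarbonyl)benzyl](isopropoxy)(pinacolato)borate | [Li+].COC(=O)c1c(C[B-]2(OC(C)C)OC(C)(C)C(C)(C)O2)cc(OC)cc1OC | intermediate
10 | methyl 2,4-dimethoxy-6-[(4,4,5,5-tetramethyl-1,3,2-dioxaborolan-2-yl)methyl]benzoate | COC(=O)c1c(OC)cc(OC)cc1CB1OC(C)(C)C(C)(C)O1 | intermediate
11 | (1S)-12-(tert-butyldimethylsilyloxy)-1-lithiododecyl N,N-diisopropylcarbamate, present as its (−)-sparteine complex (diamine not drawn) | CC(C)N(C(C)C)C(=O)O[C@@H]([Li])CCCCCCCCCCCO[Si](C)(C)C(C)(C)C | intermediate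
12 | lithium [(1S)-12-(tert-butyldimethylsilyloxy)-1-(N,N-diisopropylcarbamoyloxy)dodecyl][3,5-dimethoxy-2-(methoxycarbonyl)benzyl](pinacolato)borate | CC(C)N(C(C)C)C(=O)O[C@@H]([B-]1(Cc2cc(OC)cc(OC)c2C(=O)OC)OC(C)(C)C(C)(C)O1)CCCCCCCCCCCO[Si](C)(C)C(C)(C)C.[Li+] | intermediate
13 | methyl 2-[(2R)-13-(tert-butyldimethylsilyloxy)-2-(4,4,5,5-tetramethyl-1,3,2-dioxaborolan-2-yl)tridecyl]-4,6-dimethoxybenzoate | COC(=O)c1c(OC)cc(OC)cc1C[C@@H](CCCCCCCCCCCO[Si](C)(C)C(C)(C)C)B1OC(C)(C)C(C)(C)O1 | intermediate
14 | methyl 2-[(2R)-13-(tert-butyldimethylsilyloxy)-2-hydroxytridecyl]-4,6-dimethoxybenzoate | COC(=O)c1c(OC)cc(OC)cc1C[C@@H](CCCCCCCCCCCO[Si](C)(C)C(C)(C)C)O | intermediate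
15 | (3R)-3-[11-(tert-butyldimethylsilyloxy)undecyl]-6,8-dimethoxy-3,4-dihydro-1H-isochromen-1-one | COc1cc(OC)c2c(c1)C[C@@H](CCCCCCCCCCCO[Si](C)(C)C(C)(C)C)OC2=O | intermediate
16 | (3R)-3-[11-(tert-butyldimethylsilyloxy)undecyl]-8-hydroxy-6-methoxy-3,4-dihydro-1H-isochromen-1-one | COc1cc(O)c2c(c1)C[C@@H](CCCCCCCCCCCO[Si](C)(C)C(C)(C)C)OC2=O | intermediate
17 | (3R)-8-hydroxy-3-(11-hydroxyundecyl)-6-methoxy-3,4-dihydro-1H-isochromen-1-one | COc1cc(O)c2c(c1)C[C@@H](CCCCCCCCCCCO)OC2=O | target

Total step count: 6.
Longest linear sequence: 5 steps (steps 1, 2, 4, 5 and 6: 1 → 3 → 5 → 13 → 15 → 17). Step 3 is the one-step side branch.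

Steps most likely to fail

First, step 4.
- **Risk:** The organolithium may be lost before it reaches boron, either by proton transfer from the benzylic C–H bonds of 10 (acidified by boron and by the ortho ester) or by acyl attack on the ester. The ate complex may also shed the stabilised benzylic carbanion reversibly and so rearrange slowly.
- **Fallback:** It sets out from 5 and comes back at 15. The C3–C4 union is kept but run on an ester-free boron partner, and C1 is brought in afterwards as carbon monoxide.
- **Boron partner:** Commercial 3,5-dimethoxybenzyl bromide is borylated (B2pin2, Pd(dba)2, P(4-MeOC6H4)3, KOAc, toluene, 50 °C) to 2-(3,5-dimethoxybenzyl)-4,4,5,5-tetramethyl-1,3,2-dioxaborolane F1.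
- **Union and oxidation:** Compound 11, generated from 5 as in step 4, adds to it to give the lithium boronate ate complex F2. This rearranges on warming to the (R)-secondary boronic ester F3, and H2O2/NaOH converts that with retention to (2R)-13-(tert-butyldimethylsilyloxy)-1-(3,5-dimethoxyphenyl)tridecan-2-ol F4.
- **Bromination:** NBS in MeCN at 0 °C brominates the ring position between the side chain and a methoxy group (para to the other methoxy group). This gives (2R)-1-(2-bromo-3,5-dimethoxyphenyl)-13-(tert-butyldimethylsilyloxy)tridecan-2-ol F5.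
- **Ring closure:** Palladium-catalysed carbonylative lactonisation (Pd(OAc)2, Xantphos, CO 1 atm, Et3N, toluene, 100 °C) closes ring B to 15.

Second, step 3.
- **Risk:** Three processes may erode the step: Claisen-type self-condensation of the lithiated toluate with unreacted ester, proton exchange between anion and product, and protodeboronation of the activated benzylic C–B bond during work-up.
- **Fallback:** It sets out from 6 and comes back at 10 and involves no carbanion. Wohl–Ziegler bromination under strictly radical conditions (NBS, AIBN, PhCF3, reflux, light) gives methyl 2-(bromomethyl)-4,6-dimethoxybenzoate F6. Miyaura borylation of this benzylic bromide (B2pin2, Pd(dba)2, P(4-MeOC6H4)3, KOAc, toluene, 50 °C) then gives 10.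

Third, step 6.
- **Risk:** Discrimination between the two aryl methyl ethers may be incomplete, leading to under- or over-demethylation. The boron-activated primary oxygen may also suffer substitution by chloride.
- **Fallback:** It sets out from 15 and comes back at 17, and it overshoots on purpose and then re-methylates.
- **Exhaustive cleavage:** BBr3 (excess), CH2Cl2, −78 → 0 °C, then MeOH, removes both methyl ethers and the silyl group to give (3R)-6,8-dihydroxy-3-(11-hydroxyundecyl)-3,4-dihydro-1H-isochromen-1-one F7.
- **Selective methylation:** MeI (1 equiv), K2CO3, acetone, rt, then alkylates only the C6 phenol and gives 17. The C8 phenol is tied up in a hydrogen bond to the C1 carbonyl, and the aliphatic alcohol is not deprotonated.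

Further compounds
F1 | step 4 | 2-(3,5-dimethoxybenzyl)-4,4,5,5-tetramethyl-1,3,2-dioxaborolane | COc1cc(OC)cc(CB2OC(C)(C)C(C)(C)O2)c1
F2 | step 4 | lithium boronate ate complex from 11 and F1 | CC(C)N(C(C)C)C(=O)O[C@@H]([B-]1(Cc2cc(OC)cc(OC)c2)OC(C)(C)C(C)(C)O1)CCCCCCCCCCCO[Si](C)(C)C(C)(C)C.[Li+]
F3 | step 4 | (R)-secondary boronic ester, tert-butyl{[(12R)-13-(3,5-dimethoxyphenyl)-12-(4,4,5,5-tetramethyl-1,3,2-dioxaborolan-2-yl)tridecyl]oxy}dimethylsilane | COc1cc(OC)cc(C[C@@H](CCCCCCCCCCCO[Si](C)(C)C(C)(C)C)B2OC(C)(C)C(C)(C)O2)c1
F4 | step 4 | (2R)-13-(tert-butyldimethylsilyloxy)-1-(3,5-dimethoxyphenyl)tridecan-2-ol | COc1cc(OC)cc(C[C@@H](CCCCCCCCCCCO[Si](C)(C)C(C)(C)C)O)c1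
F5 | step 4 | (2R)-1-(2-bromo-3,5-dimethoxyphenyl)-13-(tert-butyldimethylsilyloxy)tridecan-2-ol | COc1cc(OC)c(Br)c(C[C@@H](CCCCCCCCCCCO[Si](C)(C)C(C)(C)C)O)c1
F6 | step 3 | methyl 2-(bromomethyl)-4,6-dimethoxybenzoate | COC(=O)c1c(CBr)cc(OC)cc1OC
F7 | step 6 | (3R)-6,8-dihydroxy-3-(11-hydroxyundecyl)-3,4-dihydro-1H-isochromen-1-one | Oc1cc(O)c2c(c1)C[C@@H](CCCCCCCCCCCO)OC2=O
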